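## Structural features

The target is a depside: two benzene rings joined by one ester, with the carbonyl on C1 of ring A and the oxygen on C4 of ring B. Ring A is a benzoyl unit with methoxy groups at C2 and C4, a hydroxymethyl group at C3 between them, a methyl group at C6 and one ring hydrogen at C5. Ring B is a salicylic acid with the carboxyl at C1, a free hydroxyl at C2, methyl groups at C3 and C6, the acyloxy group at C4 and a hydrogen at C5. There is no stereocenter and no stereogenic alkene, so no two stereocenters stand next to each other and nothing stereochemical has to be set in the final compound. The fragile groups are the aryl ester (cleaved by base and nucleophiles), the ring A benzylic alcohol flanked by two methoxy groups (it ionizes under acid and can be hydrogenolysed), and the 2-hydroxybenzoic acid of ring B (prone to decarboxylation on heating or in strong acid). The real difficulty is ring B: five contiguous substituents, two oxygens at C2 and C4 that must be told apart, and a carboxyl that must sit beside C2 and not between the oxygens. A second difficulty is joining a doubly ortho-substituted acid to a hindered phenol and then unmasking acid and alcohol without breaking the ester. The key step exploits the sequence C2(OH)–C3(CH3)–C4(O) of ring B: C2 comes from a ketene carbon, C3 and C4 from the two carbons of 1-siloxypropyne, and C5, C6 and C1 from the diazo carbon and the alkene of a mesaconate-type diazo ketone, so O4 arrives silylated and O2 free.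

## Logic of the disconnections

26 is traced back to 25 and then to 24 by restoring the silyl ether on the ring A benzylic oxygen and the benzyl ester on the ring B carboxyl. These are the two most reactive functions, and masking them leaves 24 as a neutral, robust compound. The forward steps must be orthogonal to the aryl ester, must not ionize the ring A benzylic carbon, and should run with hydrogenolysis first so that the benzylic C–O bond is still silylated while Pd and H2 are present.

24 is cut at the ester bond between the ring A carbonyl carbon and O4 of ring B, giving 22 and 15. This is the most convergent cut and divides the molecule into two arenes of similar size. The forward step must activate a doubly ortho-substituted acid under neutral conditions (through 23) and must acylate O4 of 15 in preference to O2.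

15 comes from 14 by cleavage of the O4–Si bond. The silyl group is the marker that the ring-forming step leaves on O4. The forward step needs a fluoride source that does not touch the benzyl ester.

14 is cut at C2–C3, C4–C5 and C1–C2 of ring B, giving 5 and 9. 5 supplies C1, C2, C5 and C6 with the carboxyl and the C6 methyl; 9 supplies C3, C4, the C3 methyl and O4. The gain is that no arene starting material is needed and the two oxygens are differentiated from the start. The forward step must deliver one regiochemistry in the (2+2) event and keep the E alkene geometry through the cascade 10, 11, 12, 13.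

5 is traced to 3 by removing the diazo group from the terminal carbon, and 3 is cut at its C2=C3 double bond into 1 and 2. This replaces acylation of a diazoalkane by a fumarate-type acid chloride, where dipolar cycloaddition to the electron-poor alkene would compete, with a diazo transfer that never exposes the alkene to a free diazoalkane. The forward steps must give the E alkene, olefinate only one carbonyl of 1, and enolize 3 at the acetyl methyl.

9 is traced to 6 through 8 and 7 by cutting the O–Si bond and the alkyne carbon–carbon bond made by one-carbon homologation. The forward step must silylate 8 on oxygen and not on carbon, which a bulky silyl chloride secures.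

22 is traced through 20, 19 and 18 to 16 by cutting in turn the C1–CO2H bond, the C1–Br bond, the O–Si bond and the C3–CH2OH bond. The symmetry of 16 makes this simple: only one position lies between two methoxy groups (metalation through 17), and the two remaining positions are equivalent (bromination, then 21). The forward steps need monobromination and a protecting group that survives the organolithium.

## Other disconnections considered

Alternative 1: The cut is made in ring A at C2–C3 and C4–C5 and leads back to the 2-pyranone A2 (methyl 6-methoxy-4-methyl-2-oxo-2H-pyran-5-carboxylate) and the alkoxyalkyne A3 (tert-butyl[(3-methoxyprop-2-yn-1-yl)oxy]dimethylsilane). In the forward direction the two would combine in a (4+2) cycloaddition with inverse electron demand, the nucleophilic propargylic carbon of A3 bonding to the methoxy-bearing C6 of A2. Decarboxylative cycloreversion of the bridged lactone would then give benzoate A1 (methyl 3-{[(tert-butyldimethylsilyl)oxy]methyl}-2,4-dimethoxy-6-methylbenzoate).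
- In its favour: every substituent of ring A is placed in one convergent operation, and the regiochemistry follows from matching the polarized alkyne with the push-pull pyranone.
- Against it here: A2 is a 6-alkoxypyranone with the reactivity of a cyclic acyl ketene acetal and A3 is a sensitive alkoxyalkyne, and each needs several steps. A1 is a doubly ortho-substituted methyl ester whose hydrolysis to the acid would be slow and would endanger the silyl ether, whereas 22 is formed directly as the acid. Ring A is also the easier ring, because the symmetry of 16 already solves its substitution pattern.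
- Comparison: on structure it addresses ring A and leaves ring B unsolved, while the chosen plan addresses the ring that has no symmetrical precursor. On mechanism the two are equal, since both rely on an oxygen-polarized alkyne for regiocontrol. On substituents set per step it is the better. On step economy it is expected to be longer than steps 6 to 9.

Alternative 2: The cut is the C1–C6 bond of ring B and leads back to the open-chain diketo-dioxinone A5 (2,2-dimethyl-6-(3,5-dioxohexan-2-yl)-4H-1,3-dioxin-4-one). In the forward direction a tertiary amine would induce aldol addition of dioxinone C5 to the terminal methyl ketone, and loss of water with enolization would give benzodioxinone A4 (7-hydroxy-2,2,5,8-tetramethyl-4H-1,3-benzodioxin-4-one).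
- In its favour: the cyclization is a mild polyketide-type aldol aromatization with no regiochemical ambiguity in ring closure, it needs no diazo compound and no light, and A4 has O4 free with O2 and the carboxyl masked together.
- Against it here: A5 is a strongly enolized tricarbonyl compound whose branch methyl must be built in from the start, because the most acidic site of the chain is the methylene between the two ketones. The benzodioxinone can only be opened to the acid by a nucleophile that would also cleave the depside ester, so A4 would have to be opened with a benzyloxide nucleophile before coupling. That converts A4 into 15 and joins the chosen route at step 10.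
- Comparison: on differentiation of O2 and O4 it is equal. On operational safety and scale it is the better. On step economy it is expected to be equal or slightly longer, since A5 needs several acylation steps and one more step leads from A4 to 15. On mechanism it is the more predictable ring closure but the less predictable precursor synthesis.

Alternative 3: The cut removes the C6–CH3 and C1–CO2H bonds of ring A together and leads back to the symmetrical bromide A7 ([(4-bromo-2,6-dimethoxyphenyl)methoxy]triisopropylsilane), which would be made from A8 (1-bromo-3,5-dimethoxybenzene). In the forward direction a hindered lithium amide would remove one of the two equivalent protons between bromine and methoxy, and loss of bromide would give the aryne. A methyl Grignard reagent would add at C6, meta to the methoxy group, and carboxylation of the resulting C1 aryl-magnesium species would give acid A6 (2,4-dimethoxy-6-methyl-3-{[(triisopropylsilyl)oxy]methyl}benzoic acid).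
- In its favour: two carbon–carbon bonds are made in one flask, the symmetry of A7 removes any choice of proton, and the methoxy group next to the aryne directs the nucleophile.
- Against it here: the amide base can add to the aryne in competition with the Grignard reagent, the Grignard reagent can metalate or exchange with A7, and three organometallic events must be timed in one pot.
- Comparison: on structure both plans reach the same kind of silyl-protected ring A acid (A6 against 22). On step economy they are equal, about four steps from A8 against four steps from 16. On mechanism the chosen sequence of bromination and bromine–lithium exchange (steps 8 and 9) is the more dependable, while the alternative is the better in bonds formed per operation. Ring B is not addressed.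

Key step: step 4

Remark on the chemistry: the target is achiral. The only stereochemical element in the route is the E geometry of the trisubstituted alkene in 3, 4, 5 and 10; intermediates 11 and 13 are racemic and transient.

## Route

Step 1
Reactants: 1 butane-2,3-dione; 2 benzyl (triphenylphosphoranylidene)acetate
Product: 3 benzyl (2E)-3-methyl-4-oxopent-2-enoate
Conditions: 1 (3 equiv), CH2Cl2, 0 °C → rt
Reagents that add atoms: none
Why: Wittig olefination of one carbonyl of the activated 1,2-diketone by the ester-stabilized ylide; thermodynamic control should place the ester trans to the larger acetyl group (E), and the excess of volatile 1 suppresses double olefination.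

Step 2
Reactants: 3 benzyl (2E)-3-methyl-4-oxopent-2-enoate
Product: 5 benzyl (2E)-5-diazo-3-methyl-4-oxopent-2-enoate, via trifluoroacetyl diketone 4 (not isolated)
Conditions: LiHMDS, THF, −78 °C (3 added to the base); CF3CO2CH2CF3, −78 °C; aq. HCl; crude 4, 4-acetamidobenzenesulfonyl azide, Et3N, H2O (1 equiv), MeCN, rt
Reagents that add atoms: 4-acetamidobenzenesulfonyl azide, CC(=O)Nc1ccc(cc1)S(=O)(=O)N=[N+]=[N-]
Why: Detrifluoroacetylative diazo transfer (Danheiser diazo transfer): kinetic enolization at the acetyl methyl and Claisen trifluoroacetylation give 4, whose activated methylene accepts the diazo group while the trifluoroacetyl group leaves on the sulfonamide nitrogen. The electron-poor alkene never meets a free diazoalkane, and no diazomethane is used.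

Step 3
Reactants: 6 ethyl acetate
Product: 9 triisopropyl(prop-1-yn-1-yloxy)silane, via lithium 1,1-dibromoprop-1-en-2-olate 7 (not isolated), via lithium prop-1-yn-1-olate 8 (not isolated)
Conditions: CH2Br2, LiTMP, THF, −78 °C; 6; LiHMDS; n-BuLi, −78 °C → rt; i-Pr3SiCl, −78 °C → rt
Reagents that add atoms: dibromomethane, BrCBr; triisopropylsilyl chloride, CC(C)[Si](Cl)(C(C)C)C(C)C
Why: Kowalski ester homologation stopped at the ynolate: LiCHBr2 adds to the ester, enolate 7 undergoes bromine–lithium exchange and 1,2-shift of the methyl group with loss of LiBr to give 8, and the bulky silyl chloride silylates 8 on oxygen.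

Step 4
Reactants: 5 benzyl (2E)-5-diazo-3-methyl-4-oxopent-2-enoate; 9 triisopropyl(prop-1-yn-1-yloxy)silane
Product: 14 benzyl 2-hydroxy-3,6-dimethyl-4-[(triisopropylsilyl)oxy]benzoate, via vinylketene 10 (not isolated), via vinylcyclobutenone 11 (not isolated), via dienylketene 12 (not isolated), via cyclohexadienone 13 (not isolated)
Conditions: 9 (1.5 equiv), hν (medium-pressure Hg lamp, Pyrex filter), degassed ClCH2CH2Cl, rt; then 80 °C
Reagents that add atoms: none
Why: Light expels N2 from 5 and the alkenyl group migrates to the carbene carbon (Wolff rearrangement), giving vinylketene 10, whose ketene carbon becomes C2 of ring B. Siloxyalkyne 9 then adds to the ketene C=C in a (2+2) cycloaddition: its methyl-bearing carbon, made nucleophilic by the oxygen lone pair, attacks the ketene carbonyl carbon (C2–C3) and the siloxy carbon joins the former diazo carbon (C4–C5), giving vinylcyclobutenone 11. Four-electron electrocyclic opening of 11, by light or on heating, gives dienylketene 12, and six-electron disrotatory electrocyclization of 12 onto the ester-bearing alkene carbon forms C1–C2 and closes ring B as the 6-membered carbocycle 13, which enolizes to the arene. The closest known reaction type is the Danheiser benzannulation of α,β-unsaturated α'-diazo ketones with siloxyalkynes; this case differs only in the ester on the alkene terminus, which makes 10 more electrophilic toward the electron-rich alkyne and leaves a doubly activated C1–H in 13 for fast tautomerization. No stereocenter is created in the product, since the sp3 centers of 11 and 13 are lost on ring opening and aromatization. The selectivity needed is the regiochemistry of the (2+2) step, secured by the polarization of 9, and retention of the E geometry, which holds the ester carbonyl away from the ketene so that lactonization to a pyranone cannot compete; Pyrex-filtered light is chosen to limit E/Z photoisomerization and excitation of the benzyl ester. The phenol of 14 is hydrogen bonded to the ester carbonyl and flanked by two substituents, so it should not trap 10.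

Step 5
Reactants: 14 benzyl 2-hydroxy-3,6-dimethyl-4-[(triisopropylsilyl)oxy]benzoate
Product: 15 benzyl 2,4-dihydroxy-3,6-dimethylbenzoate
Conditions: Bu4NF, AcOH, THF, 0 °C
Reagents that add atoms: none
Why: Fluoride-induced cleavage of the aryl silyl ether; the phenoxide leaving group makes this fast at 0 °C, and acetic acid buffering protects the benzyl ester and the electron-rich resorcinol from base.

Step 6
Reactants: 16 3,5-dimethoxytoluene
Product: 18 (2,6-dimethoxy-4-methylphenyl)methanol, via aryllithium 17 (not isolated)
Conditions: n-BuLi, THF, 0 °C → rt; (CH2O)n, 0 °C → rt; H2O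
Reagents that add atoms: paraformaldehyde (source of formaldehyde), C=O
Why: Directed ortho-metalation at the only position flanked by two methoxy groups, then hydroxymethylation of aryllithium 17 by formaldehyde released from the polymer.

Step 7
Reactants: 18 (2,6-dimethoxy-4-methylphenyl)methanol
Product: 19 tert-butyl[(2,6-dimethoxy-4-methylphenyl)methoxy]dimethylsilane
Conditions: t-BuMe2SiCl, imidazole, DMF, rt
Reagents that add atoms: tert-butyldimethylsilyl chloride, CC(C)(C)[Si](C)(C)Cl
Why: Standard silylation of a primary alcohol; the silyl ether shields the ionization-prone benzylic C–O bond and tolerates the organolithium, acylation and hydrogenolysis steps that follow.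

Step 8
Reactants: 19 tert-butyl[(2,6-dimethoxy-4-methylphenyl)methoxy]dimethylsilane
Product: 20 [(3-bromo-2,6-dimethoxy-4-methylphenyl)methoxy](tert-butyl)dimethylsilane
Conditions: NBS (1.0 equiv), MeCN, −20 → 0 °C, dark
Reagents that add atoms: N-bromosuccinimide, O=C1CCC(=O)N1Br
Why: Electrophilic aromatic bromination; the two open ring positions are equivalent by symmetry and each is ortho and para to a methoxy group, so monobromination has no regiochemical alternative, and one equivalent at low temperature limits dibromination.

Step 9
Reactants: 20 [(3-bromo-2,6-dimethoxy-4-methylphenyl)methoxy](tert-butyl)dimethylsilane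
Product: 22 3-{[(tert-butyldimethylsilyl)oxy]methyl}-2,4-dimethoxy-6-methylbenzoic acid, via aryllithium 21 (not isolated)
Conditions: n-BuLi, THF, −78 °C; CO2 (g), −78 → 0 °C; aq. HCl to pH 4, 0 °C
Reagents that add atoms: carbon dioxide, O=C=O
Why: Bromine–lithium exchange outruns deprotonation at −78 °C, and carboxylation of aryllithium 21 gives the acid directly, so no hindered ester has to be hydrolysed later.

Step 10
Reactants: 22 3-{[(tert-butyldimethylsilyl)oxy]methyl}-2,4-dimethoxy-6-methylbenzoic acid; 15 benzyl 2,4-dihydroxy-3,6-dimethylbenzoate
Product: 24 4-[(benzyloxy)carbonyl]-3-hydroxy-2,5-dimethylphenyl 3-{[(tert-butyldimethylsilyl)oxy]methyl}-2,4-dimethoxy-6-methylbenzoate, via acid chloride 23 (not isolated)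
Conditions: 22, Me2C=C(Cl)NMe2, CH2Cl2, 0 °C → rt; then 15, Et3N, DMAP (cat.), CH2Cl2, 0 °C → rt
Reagents that add atoms: none
Why: Acid chloride formation under neutral conditions with the α-chloroenamine, then base-mediated O-acylation; the ortho and para methoxy groups keep 23 reactive despite its two ortho substituents. The 4-OH of 15 is the more acidic and the only non-chelated phenol, so it should be acylated in preference to the 2-OH, which is hydrogen bonded to the ester carbonyl.

Step 11
Reactants: 24 4-[(benzyloxy)carbonyl]-3-hydroxy-2,5-dimethylphenyl 3-{[(tert-butyldimethylsilyl)oxy]methyl}-2,4-dimethoxy-6-methylbenzoate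
Product: 25 4-[(3-{[(tert-butyldimethylsilyl)oxy]methyl}-2,4-dimethoxy-6-methylbenzoyl)oxy]-2-hydroxy-3,6-dimethylbenzoic acid
Conditions: H2 (1 atm), Pd/C (10% Pd), EtOAc, rt
Reagents that add atoms: none
Why: Hydrogenolysis of the benzyl ester; the aryl ester is inert to these conditions and the ring A benzylic oxygen is still silylated, which should hold back hydrogenolysis of that C–O bond.

Step 12
Reactants: 25 4-[(3-{[(tert-butyldimethylsilyl)oxy]methyl}-2,4-dimethoxy-6-methylbenzoyl)oxy]-2-hydroxy-3,6-dimethylbenzoic acid
Product: 26 4-{[3-(hydroxymethyl)-2,4-dimethoxy-6-methylbenzoyl]oxy}-2-hydroxy-3,6-dimethylbenzoic acid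
Conditions: HF·pyridine, pyridine, THF, 0 °C → rt
Reagents that add atoms: none
Why: Fluoride cleavage of the primary silyl ether under buffered, weakly acidic and non-nucleophilic conditions that should spare the aryl ester, the salicylic acid and the acid-sensitive benzylic alcohol.

## Compound list

1 | butane-2,3-dione | CC(=O)C(C)=O | starting material
2 | benzyl (triphenylphosphoranylidene)acetate | O=C(C=P(c1ccccc1)(c1ccccc1)c1ccccc1)OCc1ccccc1 | starting material
3 | benzyl (2E)-3-methyl-4-oxopent-2-enoate | CC(=O)/C(C)=C/C(=O)OCc1ccccc1 | intermediate
4 | benzyl (2E)-6,6,6-trifluoro-3-methyl-4,6-dioxohex-2-enoate (trifluoroacetyl diketone) | O=C(CC(=O)C(F)(F)F)/C(C)=C/C(=O)OCc1ccccc1 | intermediate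
5 | benzyl (2E)-5-diazo-3-methyl-4-oxopent-2-enoate | [N-]=[N+]=CC(=O)/C(C)=C/C(=O)OCc1ccccc1 | intermediate
6 | ethyl acetate | CCOC(C)=O | starting material
7 | lithium 1,1-dibromoprop-1-en-2-olate | [Li]OC(C)=C(Br)Br | intermediate
8 | lithium prop-1-yn-1-olate | CC#CO[Li] | intermediate
9 | triisopropyl(prop-1-yn-1-yloxy)silane | CC#CO[Si](C(C)C)(C(C)C)C(C)C | intermediate
10 | benzyl (2E)-3-methyl-5-oxopenta-2,4-dienoate (vinylketene) | O=C=C/C(C)=C/C(=O)OCc1ccccc1 | intermediate
11 | benzyl (2E)-3-[3-methyl-4-oxo-2-(triisopropylsilyloxy)cyclobut-2-en-1-yl]but-2-enoate (vinylcyclobutenone, racemic) | CC1=C(O[Si](C(C)C)(C(C)C)C(C)C)C(/C(C)=C/C(=O)OCc2ccccc2)C1=O | intermediate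
12 | benzyl (2E,4E)-3,6-dimethyl-7-oxo-5-(triisopropylsilyloxy)hepta-2,4,6-trienoate (dienylketene) | O=C=C(C)/C(O[Si](C(C)C)(C(C)C)C(C)C)=C\C(C)=C\C(=O)OCc1ccccc1 | intermediate
13 | benzyl 2,5-dimethyl-6-oxo-4-(triisopropylsilyloxy)cyclohexa-2,4-diene-1-carboxylate (cyclohexadienone, racemic) | O=C1C(C)=C(O[Si](C(C)C)(C(C)C)C(C)C)C=C(C)C1C(=O)OCc1ccccc1 | intermediate
14 | benzyl 2-hydroxy-3,6-dimethyl-4-[(triisopropylsilyl)oxy]benzoate | Cc1cc(O[Si](C(C)C)(C(C)C)C(C)C)c(C)c(O)c1C(=O)OCc1ccccc1 | intermediate
15 | benzyl 2,4-dihydroxy-3,6-dimethylbenzoate | Cc1cc(O)c(C)c(O)c1C(=O)OCc1ccccc1 | intermediate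
16 | 3,5-dimethoxytoluene | COc1cc(C)cc(OC)c1 | starting material
17 | (2,6-dimethoxy-4-methylphenyl)lithium | [Li]c1c(OC)cc(C)cc1OC | intermediate
18 | (2,6-dimethoxy-4-methylphenyl)methanol | COc1cc(C)cc(OC)c1CO | intermediate
19 | tert-butyl[(2,6-dimethoxy-4-methylphenyl)methoxy]dimethylsilane | COc1cc(C)cc(OC)c1CO[Si](C)(C)C(C)(C)C | intermediate
20 | [(3-bromo-2,6-dimethoxy-4-methylphenyl)methoxy](tert-butyl)dimethylsilane | COc1cc(C)c(Br)c(OC)c1CO[Si](C)(C)C(C)(C)C | intermediate
21 | (3-{[(tert-butyldimethylsilyl)oxy]methyl}-2,4-dimethoxy-6-methylphenyl)lithium | [Li]c1c(C)cc(OC)c(CO[Si](C)(C)C(C)(C)C)c1OC | intermediate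
22 | 3-{[(tert-butyldimethylsilyl)oxy]methyl}-2,4-dimethoxy-6-methylbenzoic acid | COc1cc(C)c(C(=O)O)c(OC)c1CO[Si](C)(C)C(C)(C)C | intermediate
23 | 3-{[(tert-butyldimethylsilyl)oxy]methyl}-2,4-dimethoxy-6-methylbenzoyl chloride | COc1cc(C)c(C(Cl)=O)c(OC)c1CO[Si](C)(C)C(C)(C)C | intermediate
24 | 4-[(benzyloxy)carbonyl]-3-hydroxy-2,5-dimethylphenyl 3-{[(tert-butyldimethylsilyl)oxy]methyl}-2,4-dimethoxy-6-methylbenzoate | COc1cc(C)c(C(=O)Oc2cc(C)c(C(=O)OCc3ccccc3)c(O)c2C)c(OC)c1CO[Si](C)(C)C(C)(C)C | intermediate
25 | 4-[(3-{[(tert-butyldimethylsilyl)oxy]methyl}-2,4-dimethoxy-6-methylbenzoyl)oxy]-2-hydroxy-3,6-dimethylbenzoic acid | COc1cc(C)c(C(=O)Oc2cc(C)c(C(=O)O)c(O)c2C)c(OC)c1CO[Si](C)(C)C(C)(C)C | intermediate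
26 | 4-{[3-(hydroxymethyl)-2,4-dimethoxy-6-methylbenzoyl]oxy}-2-hydroxy-3,6-dimethylbenzoic acid | COc1cc(C)c(C(=O)Oc2cc(C)c(C(=O)O)c(O)c2C)c(OC)c1CO | target

## Step count and least certain steps

Total step count: 12. Longest linear sequence: 7 steps (16 to 26 through steps 6 to 12; the ring B branch from 1 through steps 1, 2, 4, 5, 10, 11 and 12 is equally long).

Step 4 (key step). The most likely failure is E to Z photoisomerization of the enoate in 5 or 10, after which the ester carbonyl captures the ketene and lactonization takes over. Other risks are conjugate addition of the electron-rich alkyne to the electron-poor alkene and arrest at the cyclobutenone stage if ring opening of 11 is slow. The fallback abandons the annulation for classical arene chemistry; it sets out from 16 and comes back to the route at 15. Lithiation of 16 between the methoxy groups (n-BuLi, THF) and quenching with MeI would give 1,3-dimethoxy-2,5-dimethylbenzene F1. Demethylation with BBr3 in CH2Cl2 would give 2,5-dimethylbenzene-1,3-diol F2. Kolbe–Schmitt carboxylation (KHCO3, CO2, about 120 °C) at one of the two equivalent open positions would give 2,4-dihydroxy-3,6-dimethylbenzoic acid F3. Selective O-benzylation of the carboxylate (BnBr, KHCO3, DMF, rt) would give 15.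

Step 2. Enolization may be diverted by deprotonation at the allylic methyl or by conjugate addition of the enolate to a second molecule of 3, and the amine used in the transfer may degrade the diazo enone. The fallback sets out from 3 and comes back at 5. Soft enolization (Me3SiOTf, Et3N, CH2Cl2, 0 °C) would give benzyl (2E)-3-methyl-4-[(trimethylsilyl)oxy]penta-2,4-dienoate F4. Bromination with NBS in THF at 0 °C would give benzyl (2E)-5-bromo-3-methyl-4-oxopent-2-enoate F5. Treatment with N,N'-ditosylhydrazine and DBU in THF at 0 °C would alkylate the hydrazine and eliminate two sulfinate groups to give 5.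

Step 10. Acylation may occur at O2 or at both phenols, or may be slow enough for the silyl ether to be lost to adventitious HCl. The fallback blocks O2; it sets out from 14 and comes back at 25. Benzylation of the free phenol (BnBr, K2CO3, acetone, reflux) would give benzyl 2-(benzyloxy)-3,6-dimethyl-4-[(triisopropylsilyl)oxy]benzoate F6. Desilylation (Bu4NF, AcOH, THF) would give benzyl 2-(benzyloxy)-4-hydroxy-3,6-dimethylbenzoate F7, which has one phenol only. Acylation with 23 as in step 10 would give 3-(benzyloxy)-4-[(benzyloxy)carbonyl]-2,5-dimethylphenyl 3-{[(tert-butyldimethylsilyl)oxy]methyl}-2,4-dimethoxy-6-methylbenzoate F8. Hydrogenolysis (H2, Pd/C, EtOAc) would remove both benzyl groups and give 25.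

Step 12. The free carboxylic acid together with HF may promote ionization at the ring A benzylic carbon, and separating the polar acid from fluoride and pyridinium salts may cost material through ester cleavage. The fallback reverses the order of the two deprotections; it sets out from 24 and comes back at 26. Buffered desilylation of the neutral ester (Bu4NF, AcOH, THF, 0 °C) would give 4-[(benzyloxy)carbonyl]-3-hydroxy-2,5-dimethylphenyl 3-(hydroxymethyl)-2,4-dimethoxy-6-methylbenzoate F9, which can be purified by chromatography. A short hydrogenolysis (H2, Pd/C, EtOAc, monitored closely) would then give 26 after filtration and evaporation.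

Step 6. Depolymerization of paraformaldehyde may be slow, and the alkoxide formed may add further formaldehyde, so that conversion of 17 is incomplete and hemiformal oligomers form. The fallback sets out from 16 and comes back at 18. Lithiation as in step 6 and quenching with DMF would give 2,6-dimethoxy-4-methylbenzaldehyde F10, and reduction with NaBH4 in MeOH at 0 °C would give 18.

## Further compounds

F1 | step 4 | 1,3-dimethoxy-2,5-dimethylbenzene | COc1cc(C)cc(OC)c1C
F2 | step 4 | 2,5-dimethylbenzene-1,3-diol | Cc1cc(O)c(C)c(O)c1
F3 | step 4 | 2,4-dihydroxy-3,6-dimethylbenzoic acid | Cc1cc(O)c(C)c(O)c1C(=O)O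
F4 | step 2 | benzyl (2E)-3-methyl-4-[(trimethylsilyl)oxy]penta-2,4-dienoate | C=C(O[Si](C)(C)C)/C(C)=C/C(=O)OCc1ccccc1
F5 | step 2 | benzyl (2E)-5-bromo-3-methyl-4-oxopent-2-enoate | O=C(CBr)/C(C)=C/C(=O)OCc1ccccc1
F6 | step 10 | benzyl 2-(benzyloxy)-3,6-dimethyl-4-[(triisopropylsilyl)oxy]benzoate | Cc1cc(O[Si](C(C)C)(C(C)C)C(C)C)c(C)c(OCc2ccccc2)c1C(=O)OCc1ccccc1
F7 | step 10 | benzyl 2-(benzyloxy)-4-hydroxy-3,6-dimethylbenzoate | Cc1cc(O)c(C)c(OCc2ccccc2)c1C(=O)OCc1ccccc1
F8 | step 10 | 3-(benzyloxy)-4-[(benzyloxy)carbonyl]-2,5-dimethylphenyl 3-{[(tert-butyldimethylsilyl)oxy]methyl}-2,4-dimethoxy-6-methylbenzoate | COc1cc(C)c(C(=O)Oc2cc(C)c(C(=O)OCc3ccccc3)c(OCc3ccccc3)c2C)c(OC)c1CO[Si](C)(C)C(C)(C)C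
F9 | step 12 | 4-[(benzyloxy)carbonyl]-3-hydroxy-2,5-dimethylphenyl 3-(hydroxymethyl)-2,4-dimethoxy-6-methylbenzoate | COc1cc(C)c(C(=O)Oc2cc(C)c(C(=O)OCc3ccccc3)c(O)c2C)c(OC)c1CO
F10 | step 6 | 2,6-dimethoxy-4-methylbenzaldehyde | COc1cc(C)cc(OC)c1C=O
A1 | alternative 1 | methyl 3-{[(tert-butyldimethylsilyl)oxy]methyl}-2,4-dimethoxy-6-methylbenzoate | COC(=O)c1c(C)cc(OC)c(CO[Si](C)(C)C(C)(C)C)c1OC
A2 | alternative 1 | methyl 6-methoxy-4-methyl-2-oxo-2H-pyran-5-carboxylate | COC(=O)C1=C(OC)OC(=O)C=C1C
A3 | alternative 1 | tert-butyl[(3-methoxyprop-2-yn-1-yl)oxy]dimethylsilane | COC#CCO[Si](C)(C)C(C)(C)C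
A4 | alternative 2 | 7-hydroxy-2,2,5,8-tetramethyl-4H-1,3-benzodioxin-4-one | Cc1cc(O)c(C)c2OC(C)(C)OC(=O)c12
A5 | alternative 2 | 2,2-dimethyl-6-(3,5-dioxohexan-2-yl)-4H-1,3-dioxin-4-one | CC(=O)CC(=O)C(C)C1=CC(=O)OC(C)(C)O1
A6 | alternative 3 | 2,4-dimethoxy-6-methyl-3-{[(triisopropylsilyl)oxy]methyl}benzoic acid | COc1cc(C)c(C(=O)O)c(OC)c1CO[Si](C(C)C)(C(C)C)C(C)C
A7 | alternative 3 | [(4-bromo-2,6-dimethoxyphenyl)methoxy]triisopropylsilane | COc1cc(Br)cc(OC)c1CO[Si](C(C)C)(C(C)C)C(C)C
A8 | alternative 3 | 1-bromo-3,5-dimethoxybenzene | COc1cc(Br)cc(OC)c1
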